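**Retrosynthetic overview**

- Feature: the four atoms O1–C8a–C4a–C4 shared by rings A and C are the heterodiene of an ortho-quinone methide, and C2–C3 with ring B attached is an electron-rich 4-methoxystyrene whose benzylic position (C2) carries a cation well.
- The target is traced back to its 5,7-bis-O-silyl flavanone and then to a 4-methoxyflavan; the C4 oxygen is installed in the ring-forming step and only its oxidation level is adjusted afterwards.
- Key disconnection: C3–C4 and O1–C2 of ring C, made by a chiral-acid-catalysed inverse-demand oxa-[4+2] addition of the O-methyl oxocarbenium ion (protonated 4-methoxy ortho-quinone methide) from a 2-hydroxybenzaldehyde and HC(OMe)3 to 2-prenyl-4-vinylanisole; this step sets C2.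
- Rings A and B are bought as benzaldehydes: ring A from 2,4,6-trihydroxybenzaldehyde (double silylation), ring B from 3-bromo-4-methoxybenzaldehyde (Stille prenylation, Wittig methylenation). Ring C is the only ring formed.

Key step: step 4

Remark on the chemistry: the sense of induction of a new catalytic reaction cannot be fixed in advance; the first run shows which enantiomer of the acid delivers the 2S series, and step 4 is written for it.
Remark on the chemistry: tributyl(3-methylbut-2-enyl)stannane is taken as a purchased reagent.

**Route**

Step 1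
Reactants: 1 3-bromo-4-methoxybenzaldehyde; 2 tributyl(3-methylbut-2-enyl)stannane
Product: 3 4-methoxy-3-(3-methylbut-2-enyl)benzaldehyde
Conditions: Pd(PPh3)4 (5 mol %), DMF, 95 °C
Reagents that add atoms: none
Why: Stille cross-coupling; zerovalent palladium inserts into the aryl C–Br bond, the allylic stannane transmetalates, and reductive elimination at the less hindered terminus of the prenyl ligand should give the linear prenyl arene, with the aldehyde inert under these neutral conditions.

Step 2
Reactants: 3 4-methoxy-3-(3-methylbut-2-enyl)benzaldehyde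
Product: 4 1-methoxy-2-(3-methylbut-2-enyl)-4-vinylbenzene
Conditions: Ph3PCH3Br, KOtBu, THF, 0 °C to rt
Reagents that add atoms: methyltriphenylphosphonium bromide, C[P+](c1ccccc1)(c1ccccc1)c1ccccc1.[Br-]
Why: Wittig methylenation with the non-stabilised ylide should turn the formyl group into the vinyl group and leave the prenyl alkene and the aryl ether untouched.

Step 3
Reactants: 5 2,4,6-trihydroxybenzaldehyde
Product: 6 2-hydroxy-4,6-bis(triisopropylsilyloxy)benzaldehyde
Conditions: TIPSCl (2.2 equiv), imidazole, DMF, 0 °C to rt
Reagents that add atoms: triisopropylsilyl chloride, CC(C)[Si](Cl)(C(C)C)C(C)C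
Why: Phenol silylation; the para hydroxyl and one of the two symmetry-equivalent ortho hydroxyls should react, while the last ortho hydroxyl is held in a hydrogen bond to the formyl oxygen and should resist the bulky silyl chloride.

Step 4
Reactants: 6 2-hydroxy-4,6-bis(triisopropylsilyloxy)benzaldehyde; 4 1-methoxy-2-(3-methylbut-2-enyl)-4-vinylbenzene
Product: 9 (2S,4S)-4-methoxy-2-[4-methoxy-3-(3-methylbut-2-enyl)phenyl]-5,7-bis(triisopropylsilyloxy)chroman (2,4-cis), via dimethyl acetal 7 (not isolated), via O-methyl oxocarbenium ion 8 (not isolated)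
Conditions: 3,3'-bis(2,4,6-triisopropylphenyl)-1,1'-binaphthyl-2,2'-diyl hydrogen phosphate (10 mol %, its enantiomer chosen for the 2S chroman), HC(OMe)3 (2 equiv), 4 Å MS, CH2Cl2, 0 °C; then 4 (1.5 equiv), −40 °C; Et3N quench before warming
Reagents that add atoms: trimethyl orthoformate, COC(OC)OC
Why: Proposed new method: the acid and HC(OMe)3 convert 6 into dimethyl acetal 7, loss of methanol gives O-methyl oxocarbenium ion 8 (the O-protonated 4-methoxy ortho-quinone methide) held by the chiral phosphate through ion pairing and a hydrogen bond from its phenolic OH, and the CH2 terminus of styrene 4 then bonds to C4 while the phenol oxygen collapses onto the developing 4-methoxybenzylic cation at C2. The closest known reaction types are the acid-catalysed three-component union of salicylaldehydes, orthoformates and styrenes to 2,4-cis-4-alkoxyflavans and the chiral phosphoric acid-catalysed [4+2] additions of ortho-quinone methides to styrenes, but an enantioselective form with this aldehyde-derived alkoxy heterodiene is not established. Ring C closes in a highly asynchronous inverse-electron-demand oxa-[4+2] mode, C3–C4 first and O1–C2 second, the second event being in the stepwise limit a 6-exo-trig capture of the benzylic cation by the phenol oxygen. C2 is set by the face of the styrene that the phosphate-bound heterodiene meets (catalyst control), and C4 follows from the endo placement of the aryl group, which should give the 2,4-cis (2S,4S) isomer, while a trans isomer of the same C2 configuration would converge in step 6. The step needs the vinyl group to react in preference to the prenyl alkene and the CH2 terminus to bond to C4, and both are secured by conjugation of the vinyl group with the para-methoxy ring, which raises its nucleophilicity and stabilises the cation at C2. The product must not reopen at O1–C2, which the weak acid, −40 °C and the amine quench should secure, and the silyloxy groups at C5 and C7, weaker donors than alkoxy groups, should keep 8 electrophilic enough to react at that temperature.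

Step 5
Reactants: 9 (2S,4S)-4-methoxy-2-[4-methoxy-3-(3-methylbut-2-enyl)phenyl]-5,7-bis(triisopropylsilyloxy)chroman
Product: 10 (2S,4RS)-2-[4-methoxy-3-(3-methylbut-2-enyl)phenyl]-5,7-bis(triisopropylsilyloxy)chroman-4-ol (mixture of C4 epimers)
Conditions: pyridinium p-toluenesulfonate (0.2 equiv), THF/H2O 4:1, 0 °C to rt, in the dark
Reagents that add atoms: water, O
Why: SN1 solvolysis of a benzylic methyl ether; C4 sits on a ring with oxygen donors at both ortho positions and the para position and should ionise far faster than the O1–C2 bond, and the large excess of water should capture the cation, so C2 is untouched and C4 becomes an epimer mixture of no consequence.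

Step 6
Reactants: 10 (2S,4RS)-2-[4-methoxy-3-(3-methylbut-2-enyl)phenyl]-5,7-bis(triisopropylsilyloxy)chroman-4-ol
Product: 11 (2S)-2-[4-methoxy-3-(3-methylbut-2-enyl)phenyl]-5,7-bis(triisopropylsilyloxy)chroman-4-one
Conditions: Dess–Martin periodinane (1.5 equiv), NaHCO3, CH2Cl2, 0 °C to rt
Reagents that add atoms: none
Why: Dess–Martin oxidation of a secondary benzylic alcohol under bicarbonate buffer should convert both C4 epimers into one ketone; no base strong enough for retro-oxa-Michael opening is present, so C2 should hold.

Step 7
Reactants: 11 (2S)-2-[4-methoxy-3-(3-methylbut-2-enyl)phenyl]-5,7-bis(triisopropylsilyloxy)chroman-4-one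
Product: 12 (2S)-5,7-dihydroxy-2-[4-methoxy-3-(3-methylbut-2-enyl)phenyl]chroman-4-one (4'-O-methyllicoflavanone)
Conditions: Bu4NF (2.5 equiv), AcOH (2.5 equiv), THF, 0 °C
Reagents that add atoms: none
Why: Fluoride cleavage of aryl silyl ethers; acetic acid should protonate each phenoxide as it forms, which suppresses the E1cB opening to the chalcone that racemises flavanones.

**Compound list**

1 | 3-bromo-4-methoxybenzaldehyde | COc1ccc(C=O)cc1Br | starting material
2 | tributyl(3-methylbut-2-enyl)stannane | CCCC[Sn](CCCC)(CCCC)CC=C(C)C | starting material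
3 | 4-methoxy-3-(3-methylbut-2-enyl)benzaldehyde | COc1ccc(C=O)cc1CC=C(C)C | intermediate
4 | 1-methoxy-2-(3-methylbut-2-enyl)-4-vinylbenzene | COc1ccc(C=C)cc1CC=C(C)C | intermediate
5 | 2,4,6-trihydroxybenzaldehyde | O=Cc1c(O)cc(O)cc1O | starting material
6 | 2-hydroxy-4,6-bis(triisopropylsilyloxy)benzaldehyde | O=Cc1c(O)cc(O[Si](C(C)C)(C(C)C)C(C)C)cc1O[Si](C(C)C)(C(C)C)C(C)C | intermediate
7 | 2-(dimethoxymethyl)-3,5-bis(triisopropylsilyloxy)phenol (dimethyl acetal of 6) | COC(OC)c1c(O)cc(O[Si](C(C)C)(C(C)C)C(C)C)cc1O[Si](C(C)C)(C(C)C)C(C)C | intermediate (not isolated)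
8 | O-methyl oxocarbenium ion of 6 (protonated 4-methoxy ortho-quinone methide, phosphate counter-ion not drawn) | C[O+]=Cc1c(O)cc(O[Si](C(C)C)(C(C)C)C(C)C)cc1O[Si](C(C)C)(C(C)C)C(C)C | intermediate (not isolated)
9 | (2S,4S)-4-methoxy-2-[4-methoxy-3-(3-methylbut-2-enyl)phenyl]-5,7-bis(triisopropylsilyloxy)chroman (2,4-cis) | COc1ccc([C@@H]2C[C@H](OC)c3c(O[Si](C(C)C)(C(C)C)C(C)C)cc(O[Si](C(C)C)(C(C)C)C(C)C)cc3O2)cc1CC=C(C)C | intermediate
10 | (2S,4RS)-2-[4-methoxy-3-(3-methylbut-2-enyl)phenyl]-5,7-bis(triisopropylsilyloxy)chroman-4-ol (C4 epimers) | COc1ccc([C@@H]2CC(O)c3c(O[Si](C(C)C)(C(C)C)C(C)C)cc(O[Si](C(C)C)(C(C)C)C(C)C)cc3O2)cc1CC=C(C)C | intermediate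
11 | (2S)-2-[4-methoxy-3-(3-methylbut-2-enyl)phenyl]-5,7-bis(triisopropylsilyloxy)chroman-4-one | COc1ccc([C@@H]2CC(=O)c3c(O[Si](C(C)C)(C(C)C)C(C)C)cc(O[Si](C(C)C)(C(C)C)C(C)C)cc3O2)cc1CC=C(C)C | intermediate
12 | (2S)-5,7-dihydroxy-2-[4-methoxy-3-(3-methylbut-2-enyl)phenyl]chroman-4-one (4'-O-methyllicoflavanone) | COc1ccc([C@@H]2CC(=O)c3c(O)cc(O)cc3O2)cc1CC=C(C)C | target

**Step count**

Total: 7 steps. Longest linear sequence: 6 steps (steps 1, 2, 4, 5, 6, 7 from compound 1).

**Steps most likely to fail**

Step 4. The ion pair may discriminate poorly between the two faces of the styrene. The strongly stabilised heterodiene may also react too slowly at low temperature, and warming would then allow reversible ionisation at C2 and erosion of the enantiomeric purity. Prins-type attack by the prenyl alkene is a further possible loss. The fallback sets out from 6 and 4 and uses known chemistry only. The same three-component condensation is run with an achiral acid (Sc(OTf)3, 5 mol %, HC(OMe)3, CH2Cl2, rt), which should give the racemic 2,4-cis-4-methoxyflavan F1. Steps 5 and 6, unchanged, should then give the racemic flavan-4-ol F2 and the racemic flavanone F3. F3 is submitted to kinetic resolution by Noyori-type asymmetric transfer hydrogenation with RuCl(p-cymene)[(R,R)-N-tosyl-1,2-diphenylethylenediamine] in HCO2H/Et3N, stopped near half conversion. By the usual model this catalyst should reduce the 2R ketone to the (2R,4R)-cis-flavan-4-ol F4, which is removed by chromatography. The unreacted ketone is 11, where the route is rejoined for step 7.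

Step 5. The C4 cation may lose H3 to give the flav-3-ene, or attack ring A of a second molecule. If ionisation is slow, stronger acid would be needed, and this could open the O1–C2 bond with loss of configuration at C2. The fallback sets out from 9 and omits 10. DDQ (1.3 equiv) in CH2Cl2/pH 7 buffer at 0 °C should abstract the C4 hydride, as in the known C4-selective DDQ oxidation of 5,7-dioxygenated flavans. Water adds to the resulting oxocarbenium ion and the hemiketal loses methanol to give ketone 11, where the route is rejoined. The fallback makes no compound outside the list (entry F0 below).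

Step 1. Reductive elimination may occur at the tertiary terminus of the prenyl ligand and give the 1,1-dimethylallyl isomer, or coupling next to the methoxy group may be slow and allow protodestannylation. The fallback sets out from 1. Acetalisation with ethylene glycol (TsOH, toluene, water removal) should give the bromo acetal F5. Bromine–lithium exchange (n-BuLi, THF, −78 °C), transmetalation with CuBr·SMe2 and alkylation with prenyl bromide should give the prenyl acetal F6. Hydrolysis with 1 M HCl in THF returns aldehyde 3, where the route is rejoined.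

**Further compounds**

F1 | step 4 | racemic 2,4-cis-4-methoxy-2-[4-methoxy-3-(3-methylbut-2-enyl)phenyl]-5,7-bis(triisopropylsilyloxy)chroman | COc1ccc(C2CC(OC)c3c(O[Si](C(C)C)(C(C)C)C(C)C)cc(O[Si](C(C)C)(C(C)C)C(C)C)cc3O2)cc1CC=C(C)C
F2 | step 4 | racemic 2-[4-methoxy-3-(3-methylbut-2-enyl)phenyl]-5,7-bis(triisopropylsilyloxy)chroman-4-ol | COc1ccc(C2CC(O)c3c(O[Si](C(C)C)(C(C)C)C(C)C)cc(O[Si](C(C)C)(C(C)C)C(C)C)cc3O2)cc1CC=C(C)C
F3 | step 4 | racemic 2-[4-methoxy-3-(3-methylbut-2-enyl)phenyl]-5,7-bis(triisopropylsilyloxy)chroman-4-one | COc1ccc(C2CC(=O)c3c(O[Si](C(C)C)(C(C)C)C(C)C)cc(O[Si](C(C)C)(C(C)C)C(C)C)cc3O2)cc1CC=C(C)C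
F4 | step 4 | (2R,4R)-2-[4-methoxy-3-(3-methylbut-2-enyl)phenyl]-5,7-bis(triisopropylsilyloxy)chroman-4-ol (2,4-cis) | COc1ccc([C@H]2C[C@@H](O)c3c(O[Si](C(C)C)(C(C)C)C(C)C)cc(O[Si](C(C)C)(C(C)C)C(C)C)cc3O2)cc1CC=C(C)C
F0 | step 5 | none | none
F5 | step 1 | 2-(3-bromo-4-methoxyphenyl)-1,3-dioxolane | COc1ccc(C2OCCO2)cc1Br
F6 | step 1 | 2-[4-methoxy-3-(3-methylbut-2-enyl)phenyl]-1,3-dioxolane | COc1ccc(C2OCCO2)cc1CC=C(C)C
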